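**Abbreviations and locants.** TBS = tert-butyldimethylsilyl, TES = triethylsilyl, CSA = camphor-10-sulfonic acid, (−)-MIB = (2S)-3-exo-morpholinoisoborneol. Oxolane locants: O1, C2 (quaternary), C3 (carbinol), C4, C5; C6=C7 is the alkene on C5.

**Assumption.** The facial sense of the two chiral ligands (steps 4 and 18) is taken from their behaviour with cyclohex-2-enone and with simple aldehydes; either antipode of each ligand is available if the sense must be reversed.

## Retrosynthetic overview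

- The target is reached by allylic oxidation and desilylation of a silylated oxolane. In that oxolane one operation cuts the ring bond O1–C2 and the chain bond C5–C6, giving a cyclohexane-bearing 2-alkyne and a small β,γ-epoxy aldehyde.
- Enabling feature: O1 sits on C5, which is allylic to C6=C7 and therefore accessible by alkenyl-metal addition to an aldehyde. O1 is four atoms from the fully substituted C2, and C2–C3 is carried as a (2R,3R)-epoxide, so the C5 oxygen opens the epoxide 5-endo at tertiary C2 with inversion while C3 keeps its oxygen.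
- The epoxy aldehyde comes from geraniol by Sharpless epoxidation and a one-carbon dithiane homologation.
- The alkyne comes from benzoquinone monoketal: asymmetric conjugate addition, two α′-alkylations (quaternary carbon), methyl addition, then dibromo-olefination, selective Negishi methylation and hydroxymethylation for the (Z)-tetrasubstituted alkene.
- Ring order: the carbocycle is present from the start; the oxolane is closed last, in step 18.

Key step: step 18

## Route

Step 1
Reactants: 1 geraniol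
Product: 2 [(2R,3R)-3-methyl-3-(4-methylpent-3-en-1-yl)oxiran-2-yl]methanol
Conditions: Ti(OiPr)4 (5 mol %), D-(−)-diisopropyl tartrate (6 mol %), t-BuOOH, 4 Å MS, CH2Cl2, −20 °C
Reagents that add atoms: tert-butyl hydroperoxide, CC(C)(C)OO
Why: Sharpless asymmetric epoxidation, in which the allylic hydroxyl directs oxidation to the 2,3-alkene only and the D-(−)-tartrate delivers oxygen to the face that gives the (2R,3R)-epoxide.

Step 2
Reactants: 2 [(2R,3R)-3-methyl-3-(4-methylpent-3-en-1-yl)oxiran-2-yl]methanol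
Product: 4 2-{[(2R,3R)-3-methyl-3-(4-methylpent-3-en-1-yl)oxiran-2-yl]methyl}-1,3-dithiane, via epoxy triflate 3 (not isolated)
Conditions: Tf2O, 2,6-lutidine, CH2Cl2, −78 °C; then added to 2-lithio-1,3-dithiane (from 1,3-dithiane, n-BuLi, THF, −30 °C; 2.5 equiv), −78 → −40 °C
Reagents that add atoms: 2-lithio-1,3-dithiane, [Li]C1SCCCS1 (from 1,3-dithiane, C1CSCSC1, and n-BuLi)
Why: SN2 alkylation of the Corey–Seebach formyl-anion equivalent by the cold primary triflate should be much faster than attack on the hindered trisubstituted epoxide, and no stereocentre is touched.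

Step 3
Reactants: 4 2-{[(2R,3R)-3-methyl-3-(4-methylpent-3-en-1-yl)oxiran-2-yl]methyl}-1,3-dithiane
Product: 5 2-[(2R,3R)-3-methyl-3-(4-methylpent-3-en-1-yl)oxiran-2-yl]acetaldehyde
Conditions: MeI, CaCO3, MeCN/H2O (9:1), 35 °C; used crude at once in step 18
Reagents that add atoms: water, O
Why: S-methylation and hydrolysis of the dithioacetal under buffered, non-basic conditions should unmask the aldehyde without the E1cB opening to which a β,γ-epoxy aldehyde is prone.

Step 4
Reactants: 6 4,4-dimethoxycyclohexa-2,5-dien-1-one; 7 tert-butyl(3-iodopropoxy)dimethylsilane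
Product: 9 (5S)-5-{3-[(tert-butyldimethylsilyl)oxy]propyl}-4,4-dimethoxycyclohex-2-en-1-one, via dialkylzinc 8 (not isolated)
Conditions: 7, Et2Zn, CuI (cat.), neat, 50 °C, then volatiles removed; Cu(OTf)2 (2 mol %), (R,S,S)-O,O′-(1,1′-binaphthyl-2,2′-diyl) N,N-bis(1-phenylethyl)phosphoramidite (4 mol %), 6, toluene, −25 °C; aq NH4Cl
Reagents that add atoms: none
Why: Iodine–zinc exchange gives the functionalised dialkylzinc, and copper/phosphoramidite-catalysed asymmetric conjugate addition to the quinone monoketal should set C5 (S) under ligand control, stopping at mono-addition because the zinc enolate is inert.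

Step 5
Reactants: 9 (5S)-5-{3-[(tert-butyldimethylsilyl)oxy]propyl}-4,4-dimethoxycyclohex-2-en-1-one
Product: 11 (5S)-5-{3-[(tert-butyldimethylsilyl)oxy]propyl}-4,4-dimethoxy-6-methylcyclohex-2-en-1-one (C6 epimers), via lithium dienolate 10 (not isolated)
Conditions: LiN(iPr)2, THF, −78 °C; MeI, −78 → −20 °C
Reagents that add atoms: iodomethane, CI
Why: Kinetic α′-deprotonation of the cross-conjugated enone (C4 is fully substituted, so there is no γ-hydrogen) and enolate methylation; the new centre is levelled in step 6.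

Step 6
Reactants: 11 (5S)-5-{3-[(tert-butyldimethylsilyl)oxy]propyl}-4,4-dimethoxy-6-methylcyclohex-2-en-1-one
Product: 13 (5S,6S)-5-{3-[(tert-butyldimethylsilyl)oxy]propyl}-4,4-dimethoxy-6-methyl-6-(prop-2-en-1-yl)cyclohex-2-en-1-one, via lithium enolate 12 (not isolated)
Conditions: LiN(iPr)2, THF, −78 → 0 °C; allyl bromide, DMPU, −78 → 0 °C
Reagents that add atoms: allyl bromide, C=CCBr
Why: Alkylation of the tetrasubstituted enolate builds the quaternary carbon, with allyl expected to enter anti to the neighbouring C5 side chain (1,2-induction in cyclohexenone enolate alkylation) to give the trans (6S) arrangement.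

Step 7
Reactants: 13 (5S,6S)-5-{3-[(tert-butyldimethylsilyl)oxy]propyl}-4,4-dimethoxy-6-methyl-6-(prop-2-en-1-yl)cyclohex-2-en-1-one
Product: 14 (2S,3S)-3-{3-[(tert-butyldimethylsilyl)oxy]propyl}-4,4-dimethoxy-2-methyl-2-(prop-2-en-1-yl)cyclohexan-1-one
Conditions: [(Ph3P)CuH]6 (0.4 equiv), benzene, H2O (2 equiv), rt
Reagents that add atoms: none
Why: Copper hydride conjugate reduction (hydride to the β-carbon, protonation of the copper enolate) should saturate the enone while sparing the isolated terminal alkene and the ketal.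

Step 8
Reactants: 14 (2S,3S)-3-{3-[(tert-butyldimethylsilyl)oxy]propyl}-4,4-dimethoxy-2-methyl-2-(prop-2-en-1-yl)cyclohexan-1-one
Product: 15 (1S,2S,3S)-3-{3-[(tert-butyldimethylsilyl)oxy]propyl}-4,4-dimethoxy-1,2-dimethyl-2-(prop-2-en-1-yl)cyclohexan-1-ol
Conditions: MeMgBr, CeCl3 (dried), THF, −78 → 0 °C; aq NH4Cl
Reagents that add atoms: methylmagnesium bromide, C[Mg]Br
Why: Organocerium 1,2-addition suppresses enolisation of the hindered ketone, and methyl is expected to attack axially, anti to the axial C2 methyl of the chair that keeps the C2 allyl and C3 side chain equatorial, so the hydroxyl ends cis to the C2 methyl (1S).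

Step 9
Reactants: 15 (1S,2S,3S)-3-{3-[(tert-butyldimethylsilyl)oxy]propyl}-4,4-dimethoxy-1,2-dimethyl-2-(prop-2-en-1-yl)cyclohexan-1-ol
Product: 16 triethylsilyl ether of 15
Conditions: TESOTf, 2,6-lutidine, CH2Cl2, −78 → 0 °C
Reagents that add atoms: triethylsilyl trifluoromethanesulfonate, CC[Si](CC)(CC)OS(=O)(=O)C(F)(F)F
Why: Silyl triflate silylation of the hindered tertiary alcohol, to which ketone-derived dimethyl ketals are inert at this temperature; it prevents the hydroxyl from closing onto the electrophilic side chain in steps 11 and 12.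

Step 10
Reactants: 16 triethylsilyl ether of 15
Product: 18 2-[(1S,2S,6S)-6-{3-[(tert-butyldimethylsilyl)oxy]propyl}-5,5-dimethoxy-1,2-dimethyl-2-[(triethylsilyl)oxy]cyclohexyl]ethan-1-ol, via aldehyde 17 (not isolated)
Conditions: O3, CH2Cl2/MeOH, −78 °C; then NaBH4, −78 → 0 °C
Reagents that add atoms: ozone, [O-][O+]=O
Why: Ozonolysis of the only alkene with reductive borohydride work-up gives the two-carbon alcohol directly.

Step 11
Reactants: 18 2-[(1S,2S,6S)-6-{3-[(tert-butyldimethylsilyl)oxy]propyl}-5,5-dimethoxy-1,2-dimethyl-2-[(triethylsilyl)oxy]cyclohexyl]ethan-1-ol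
Product: 19 tert-butyl{3-[(1S,2S,3S)-2-(2-iodoethyl)-6,6-dimethoxy-2,3-dimethyl-3-[(triethylsilyl)oxy]cyclohexyl]propoxy}dimethylsilane
Conditions: I2, PPh3, imidazole, CH2Cl2, 0 °C → rt
Reagents that add atoms: iodine, II
Why: Appel-type iodination of the primary alcohol by SN2 displacement of the alkoxyphosphonium ion.

Step 12
Reactants: 19 tert-butyl{3-[(1S,2S,3S)-2-(2-iodoethyl)-6,6-dimethoxy-2,3-dimethyl-3-[(triethylsilyl)oxy]cyclohexyl]propoxy}dimethylsilane
Product: 20 tert-butyl{3-[(1S,2S,3S)-6,6-dimethoxy-2,3-dimethyl-2-(pent-3-yn-1-yl)-3-[(triethylsilyl)oxy]cyclohexyl]propoxy}dimethylsilane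
Conditions: LiC≡CCH3, THF/DMPU, −78 °C → rt
Reagents that add atoms: 1-propynyllithium, [Li]C#CC
Why: SN2 alkylation of the acetylide by the unhindered primary iodide in a dipolar medium installs the 2-alkyne needed for step 18.

Step 13
Reactants: 20 tert-butyl{3-[(1S,2S,3S)-6,6-dimethoxy-2,3-dimethyl-2-(pent-3-yn-1-yl)-3-[(triethylsilyl)oxy]cyclohexyl]propoxy}dimethylsilane
Product: 21 (2S,3S,4S)-2-{3-[(tert-butyldimethylsilyl)oxy]propyl}-3,4-dimethyl-3-(pent-3-yn-1-yl)-4-[(triethylsilyl)oxy]cyclohexan-1-one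
Conditions: 10% aq oxalic acid, SiO2, CH2Cl2, rt
Reagents that add atoms: water, O
Why: Mild hydrolysis of the dimethyl ketal on wet silica should leave both silyl ethers and the α-stereocentre untouched.

Step 14
Reactants: 21 (2S,3S,4S)-2-{3-[(tert-butyldimethylsilyl)oxy]propyl}-3,4-dimethyl-3-(pent-3-yn-1-yl)-4-[(triethylsilyl)oxy]cyclohexan-1-one
Product: 22 tert-butyl{3-[(1S,2S,3S)-6-(dibromomethylidene)-2,3-dimethyl-2-(pent-3-yn-1-yl)-3-[(triethylsilyl)oxy]cyclohexyl]propoxy}dimethylsilane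
Conditions: CBr4, P(OiPr)3, CH2Cl2, 0 °C → rt; aq NaHCO3
Reagents that add atoms: carbon tetrabromide, BrC(Br)(Br)Br
Why: Ramirez dibromo-olefination with the phosphite-derived dibromomethylene ylide, the variant that works on hindered, enolisable ketones under neutral conditions.

Step 15
Reactants: 22 tert-butyl{3-[(1S,2S,3S)-6-(dibromomethylidene)-2,3-dimethyl-2-(pent-3-yn-1-yl)-3-[(triethylsilyl)oxy]cyclohexyl]propoxy}dimethylsilane
Product: 23 tert-butyl{3-[(1S,2S,3S,6Z)-6-(1-bromoethylidene)-2,3-dimethyl-2-(pent-3-yn-1-yl)-3-[(triethylsilyl)oxy]cyclohexyl]propoxy}dimethylsilane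
Conditions: MeZnCl, PdCl2(DPEphos) (5 mol %), THF, 0 °C → rt
Reagents that add atoms: methylzinc chloride, C[Zn]Cl
Why: Selective Negishi mono-methylation, in which zerovalent palladium should insert into the less hindered C–Br bond (syn to the ring CH2) and leave the bromine syn to the substituted ring carbon, giving the (Z)-bromoalkene.

Step 16
Reactants: 23 tert-butyl{3-[(1S,2S,3S,6Z)-6-(1-bromoethylidene)-2,3-dimethyl-2-(pent-3-yn-1-yl)-3-[(triethylsilyl)oxy]cyclohexyl]propoxy}dimethylsilane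
Product: 25 (2Z)-2-[(2R,3S,4S)-2-{3-[(tert-butyldimethylsilyl)oxy]propyl}-3,4-dimethyl-3-(pent-3-yn-1-yl)-4-[(triethylsilyl)oxy]cyclohexylidene]propan-1-ol, via alkenyllithium 24 (not isolated)
Conditions: t-BuLi (2.1 equiv), THF, −78 °C; then CH2O (monomeric, THF), −78 → 0 °C; aq NH4Cl
Reagents that add atoms: formaldehyde, C=O
Why: Bromine–lithium exchange and trapping by formaldehyde both proceed with retention at the alkenyl carbon, so the hydroxymethyl group takes the place of bromine syn to the substituted ring carbon.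

Step 17
Reactants: 25 (2Z)-2-[(2R,3S,4S)-2-{3-[(tert-butyldimethylsilyl)oxy]propyl}-3,4-dimethyl-3-(pent-3-yn-1-yl)-4-[(triethylsilyl)oxy]cyclohexylidene]propan-1-ol
Product: 26 tert-butyldimethylsilyl ether of 25
Conditions: TBSCl, imidazole, DMF, rt
Reagents that add atoms: tert-butyldimethylsilyl chloride, CC(C)(C)[Si](C)(C)Cl
Why: Standard silylation of the primary allylic alcohol, so that the only free hydroxyl generated in step 18 is the one at C5.

Step 18
Reactants: 26 tert-butyldimethylsilyl ether of 25; 5 2-[(2R,3R)-3-methyl-3-(4-methylpent-3-en-1-yl)oxiran-2-yl]acetaldehyde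
Product: 30 (2S,3R,5R)-2-methyl-2-(4-methylpent-3-en-1-yl)-5-[(2E)-5-(silylated cyclohexyl)pent-2-en-2-yl]oxolan-3-ol (full structure in the list), via alkenylzirconocene 27 (not isolated), via alkenylzinc 28 (not isolated), via epoxy alcohol 29 (not isolated)
Conditions: 26, Cp2Zr(H)Cl (1.1 equiv), CH2Cl2, rt; solvent switch to toluene, Me2Zn (1.2 equiv), −65 °C; (−)-MIB (10 mol %), then 5 (1.5 equiv), −30 → 0 °C; then CSA (3 equiv) in CH2Cl2, 0 °C → rt
Reagents that add atoms: none
Why: syn-Hydrozirconation of the 2-alkyne puts zirconium on the methyl-bearing carbon, zirconium-to-zinc exchange with retention gives the (E)-alkenylzinc, and the zinc alkoxide of (−)-MIB should deliver it to the Si face of aldehyde 5 to form C5–C6 and the (5R) alkoxide of 29, the closest known reaction type being amino-alcohol-catalysed addition of alkenylzirconocene-derived alkenylzinc reagents to aldehydes. Acidification with CSA then frees the C5 hydroxyl and activates the epoxide, and O1 attacks the fully substituted epoxide carbon C2 from the side opposite the breaking C2–O bond, the closest known reaction type being acid-catalysed cyclisation of 3,4-epoxy alcohols with trisubstituted epoxides to oxolan-3-ols. The oxolane ring (O1, C2, C3, C4, C5) closes in the 5-endo mode at the epoxide, which is favoured over 4-exo oxetane formation at secondary C3 because the developing positive charge is best carried by tertiary C2 and the four-membered alternative is strained. C5 (R) is set by the chiral ligand, C2 (S) arises by inversion of the (R)-configured epoxide carbon laid down in step 1, C3 (R) keeps the configuration and the oxygen of the epoxide, and the (E) geometry of C6=C7 is fixed by the syn hydrometalation. The step needs regioselective hydrozirconation (methyl over methylene terminus, helped by equilibration), addition faster than enolisation or β-elimination of the β,γ-epoxy aldehyde (secured by the non-basic organozinc), and endo-selective epoxide opening (secured because the only free hydroxyl stands four atoms from C2 while every other oxygen is silylated). In one flask it joins the two halves and creates the C5–C6 bond, the trisubstituted alkene, the oxolane ring and two of its three stereocentres.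

Step 19
Reactants: 30 silylated oxolan-3-ol from step 18
Product: 31 (2Z)-2-[(2R,3S,4S)-4-hydroxy-2-(3-hydroxypropyl)-3,4-dimethyl-3-{(3E)-4-[(2R,4R,5S)-4-hydroxy-5-methyl-5-(4-methylpent-3-en-1-yl)oxolan-2-yl]pent-3-en-1-yl}cyclohexylidene]propan-1-ol
Conditions: HF·pyridine, pyridine, THF, 0 °C → rt
Reagents that add atoms: none
Why: Buffered fluoride cleavage of the two TBS ethers and the tertiary TES ether, driven by Si–F bond formation, with no stereocentre involved.

Step 20
Reactants: 31 (2Z)-2-[(2R,3S,4S)-4-hydroxy-2-(3-hydroxypropyl)-3,4-dimethyl-3-{(3E)-4-[(2R,4R,5S)-4-hydroxy-5-methyl-5-(4-methylpent-3-en-1-yl)oxolan-2-yl]pent-3-en-1-yl}cyclohexylidene]propan-1-ol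
Product: 32 (2Z)-2-[(2R,3S,4S)-4-hydroxy-2-(3-hydroxypropyl)-3,4-dimethyl-3-{(3E)-4-[(2R,4R,5S)-4-hydroxy-5-methyl-5-(4-methylpent-3-en-1-yl)oxolan-2-yl]pent-3-en-1-yl}cyclohexylidene]propanal
Conditions: MnO2 (activated), CH2Cl2, rt
Reagents that add atoms: none
Why: MnO2 oxidises only the allylic primary alcohol, leaving the saturated primary, secondary and tertiary hydroxyls and the alkene geometry unchanged.

## Compound list

1 | geraniol, (2E)-3,7-dimethylocta-2,6-dien-1-ol | CC(C)=CCC/C(C)=C/CO | starting material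
2 | [(2R,3R)-3-methyl-3-(4-methylpent-3-en-1-yl)oxiran-2-yl]methanol | CC(C)=CCC[C@@]1(C)O[C@@H]1CO | intermediate
3 | [(2R,3R)-3-methyl-3-(4-methylpent-3-en-1-yl)oxiran-2-yl]methyl trifluoromethanesulfonate | CC(C)=CCC[C@@]1(C)O[C@@H]1COS(=O)(=O)C(F)(F)F | intermediate
4 | 2-{[(2R,3R)-3-methyl-3-(4-methylpent-3-en-1-yl)oxiran-2-yl]methyl}-1,3-dithiane | CC(C)=CCC[C@@]1(C)O[C@@H]1CC1SCCCS1 | intermediate
5 | 2-[(2R,3R)-3-methyl-3-(4-methylpent-3-en-1-yl)oxiran-2-yl]acetaldehyde | CC(C)=CCC[C@@]1(C)O[C@@H]1CC=O | intermediate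
6 | 4,4-dimethoxycyclohexa-2,5-dien-1-one | COC1(OC)C=CC(=O)C=C1 | starting material
7 | tert-butyl(3-iodopropoxy)dimethylsilane | CC(C)(C)[Si](C)(C)OCCCI | starting material
8 | bis{3-[(tert-butyldimethylsilyl)oxy]propyl}zinc | CC(C)(C)[Si](C)(C)OCCC[Zn]CCCO[Si](C)(C)C(C)(C)C | intermediate
9 | (5S)-5-{3-[(tert-butyldimethylsilyl)oxy]propyl}-4,4-dimethoxycyclohex-2-en-1-one | O=C1C=CC(OC)(OC)[C@@H](CCCO[Si](C)(C)C(C)(C)C)C1 | intermediate
10 | lithium dienolate of 9 (α′-enolate) | [Li]OC1=C[C@H](CCCO[Si](C)(C)C(C)(C)C)C(OC)(OC)C=C1 | intermediate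
11 | (5S)-5-{3-[(tert-butyldimethylsilyl)oxy]propyl}-4,4-dimethoxy-6-methylcyclohex-2-en-1-one, C6 epimers | O=C1C=CC(OC)(OC)[C@@H](CCCO[Si](C)(C)C(C)(C)C)C1C | intermediate
12 | lithium enolate of 11 (α′-enolate) | [Li]OC1=C(C)[C@H](CCCO[Si](C)(C)C(C)(C)C)C(OC)(OC)C=C1 | intermediate
13 | (5S,6S)-5-{3-[(tert-butyldimethylsilyl)oxy]propyl}-4,4-dimethoxy-6-methyl-6-(prop-2-en-1-yl)cyclohex-2-en-1-one | C=CC[C@@]1(C)[C@H](CCCO[Si](C)(C)C(C)(C)C)C(OC)(OC)C=CC1=O | intermediate
14 | (2S,3S)-3-{3-[(tert-butyldimethylsilyl)oxy]propyl}-4,4-dimethoxy-2-methyl-2-(prop-2-en-1-yl)cyclohexan-1-one | C=CC[C@@]1(C)[C@H](CCCO[Si](C)(C)C(C)(C)C)C(OC)(OC)CCC1=O | intermediate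
15 | (1S,2S,3S)-3-{3-[(tert-butyldimethylsilyl)oxy]propyl}-4,4-dimethoxy-1,2-dimethyl-2-(prop-2-en-1-yl)cyclohexan-1-ol | C=CC[C@@]1(C)[C@H](CCCO[Si](C)(C)C(C)(C)C)C(OC)(OC)CC[C@]1(C)O | intermediate
16 | triethylsilyl ether of 15, tert-butyl{3-[(1S,2S,3S)-6,6-dimethoxy-2,3-dimethyl-2-(prop-2-en-1-yl)-3-[(triethylsilyl)oxy]cyclohexyl]propoxy}dimethylsilane | C=CC[C@@]1(C)[C@H](CCCO[Si](C)(C)C(C)(C)C)C(OC)(OC)CC[C@]1(C)O[Si](CC)(CC)CC | intermediate
17 | 2-[(1S,2S,6S)-6-{3-[(tert-butyldimethylsilyl)oxy]propyl}-5,5-dimethoxy-1,2-dimethyl-2-[(triethylsilyl)oxy]cyclohexyl]acetaldehyde | O=CC[C@@]1(C)[C@H](CCCO[Si](C)(C)C(C)(C)C)C(OC)(OC)CC[C@]1(C)O[Si](CC)(CC)CC | intermediate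
18 | 2-[(1S,2S,6S)-6-{3-[(tert-butyldimethylsilyl)oxy]propyl}-5,5-dimethoxy-1,2-dimethyl-2-[(triethylsilyl)oxy]cyclohexyl]ethan-1-ol | OCC[C@@]1(C)[C@H](CCCO[Si](C)(C)C(C)(C)C)C(OC)(OC)CC[C@]1(C)O[Si](CC)(CC)CC | intermediate
19 | tert-butyl{3-[(1S,2S,3S)-2-(2-iodoethyl)-6,6-dimethoxy-2,3-dimethyl-3-[(triethylsilyl)oxy]cyclohexyl]propoxy}dimethylsilane | ICC[C@@]1(C)[C@H](CCCO[Si](C)(C)C(C)(C)C)C(OC)(OC)CC[C@]1(C)O[Si](CC)(CC)CC | intermediate
20 | tert-butyl{3-[(1S,2S,3S)-6,6-dimethoxy-2,3-dimethyl-2-(pent-3-yn-1-yl)-3-[(triethylsilyl)oxy]cyclohexyl]propoxy}dimethylsilane | CC#CCC[C@@]1(C)[C@H](CCCO[Si](C)(C)C(C)(C)C)C(OC)(OC)CC[C@]1(C)O[Si](CC)(CC)CC | intermediate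
21 | (2S,3S,4S)-2-{3-[(tert-butyldimethylsilyl)oxy]propyl}-3,4-dimethyl-3-(pent-3-yn-1-yl)-4-[(triethylsilyl)oxy]cyclohexan-1-one | CC#CCC[C@@]1(C)[C@H](CCCO[Si](C)(C)C(C)(C)C)C(=O)CC[C@]1(C)O[Si](CC)(CC)CC | intermediate
22 | tert-butyl{3-[(1S,2S,3S)-6-(dibromomethylidene)-2,3-dimethyl-2-(pent-3-yn-1-yl)-3-[(triethylsilyl)oxy]cyclohexyl]propoxy}dimethylsilane | CC#CCC[C@@]1(C)[C@H](CCCO[Si](C)(C)C(C)(C)C)C(=C(Br)Br)CC[C@]1(C)O[Si](CC)(CC)CC | intermediate
23 | tert-butyl{3-[(1S,2S,3S,6Z)-6-(1-bromoethylidene)-2,3-dimethyl-2-(pent-3-yn-1-yl)-3-[(triethylsilyl)oxy]cyclohexyl]propoxy}dimethylsilane | CC#CCC[C@@]1(C)[C@H](CCCO[Si](C)(C)C(C)(C)C)/C(=C(/C)Br)CC[C@]1(C)O[Si](CC)(CC)CC | intermediate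
24 | alkenyllithium from 23 (lithium in place of bromine, geometry retained) | CC#CCC[C@@]1(C)[C@H](CCCO[Si](C)(C)C(C)(C)C)/C(=C(/C)[Li])CC[C@]1(C)O[Si](CC)(CC)CC | intermediate
25 | (2Z)-2-[(2R,3S,4S)-2-{3-[(tert-butyldimethylsilyl)oxy]propyl}-3,4-dimethyl-3-(pent-3-yn-1-yl)-4-[(triethylsilyl)oxy]cyclohexylidene]propan-1-ol | CC#CCC[C@@]1(C)[C@H](CCCO[Si](C)(C)C(C)(C)C)/C(=C(/C)CO)CC[C@]1(C)O[Si](CC)(CC)CC | intermediate
26 | tert-butyldimethylsilyl ether of 25 (primary allylic oxygen silylated; 2Z; ring 2R,3S,4S) | CC#CCC[C@@]1(C)[C@H](CCCO[Si](C)(C)C(C)(C)C)/C(=C(/C)CO[Si](C)(C)C(C)(C)C)CC[C@]1(C)O[Si](CC)(CC)CC | intermediate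
27 | chlorobis(cyclopentadienyl)zirconium (E)-alkenyl from 26, zirconium on the methyl-bearing alkene carbon | Cl[Zr](C1C=CC=C1)(C1C=CC=C1)/C(C)=C/CC[C@@]1(C)[C@H](CCCO[Si](C)(C)C(C)(C)C)/C(=C(/C)CO[Si](C)(C)C(C)(C)C)CC[C@]1(C)O[Si](CC)(CC)CC | intermediate
28 | methylzinc (E)-alkenyl from 27 | C[Zn]/C(C)=C/CC[C@@]1(C)[C@H](CCCO[Si](C)(C)C(C)(C)C)/C(=C(/C)CO[Si](C)(C)C(C)(C)C)CC[C@]1(C)O[Si](CC)(CC)CC | intermediate
29 | (2R,3E)-3-methyl-1-[(2R,3R)-3-methyl-3-(4-methylpent-3-en-1-yl)oxiran-2-yl]-6-(silylated cyclohexyl of 26)hex-3-en-2-ol | CC(C)=CCC[C@@]1(C)O[C@@H]1C[C@@H](O)/C(C)=C/CC[C@@]2(C)[C@H](CCCO[Si](C)(C)C(C)(C)C)/C(=C(/C)CO[Si](C)(C)C(C)(C)C)CC[C@]2(C)O[Si](CC)(CC)CC | intermediate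
30 | (2S,3R,5R)-2-methyl-2-(4-methylpent-3-en-1-yl)oxolan-3-ol carrying at C5 the (2E)-pent-2-en-2-yl chain to the cyclohexane; the two primary oxygens are TBS ethers and the tertiary ring oxygen a TES ether (tris-silyl ether of 31) | CC(C)=CCC[C@]1(C)O[C@@H](/C(C)=C/CC[C@@]2(C)[C@H](CCCO[Si](C)(C)C(C)(C)C)/C(=C(/C)CO[Si](C)(C)C(C)(C)C)CC[C@]2(C)O[Si](CC)(CC)CC)C[C@H]1O | intermediate
31 | (2Z)-2-[(2R,3S,4S)-4-hydroxy-2-(3-hydroxypropyl)-3,4-dimethyl-3-{(3E)-4-[(2R,4R,5S)-4-hydroxy-5-methyl-5-(4-methylpent-3-en-1-yl)oxolan-2-yl]pent-3-en-1-yl}cyclohexylidene]propan-1-ol | CC(C)=CCC[C@]1(C)O[C@@H](/C(C)=C/CC[C@@]2(C)[C@H](CCCO)/C(=C(/C)CO)CC[C@]2(C)O)C[C@H]1O | intermediate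
32 | (2Z)-2-[(2R,3S,4S)-4-hydroxy-2-(3-hydroxypropyl)-3,4-dimethyl-3-{(3E)-4-[(2R,4R,5S)-4-hydroxy-5-methyl-5-(4-methylpent-3-en-1-yl)oxolan-2-yl]pent-3-en-1-yl}cyclohexylidene]propanal | CC(C)=CCC[C@]1(C)O[C@@H](/C(C)=C/CC[C@@]2(C)[C@H](CCCO)/C(=C(/C)C=O)CC[C@]2(C)O)C[C@H]1O | target

## Step count and risks

Total step count: 20. Longest linear sequence: 17 (steps 4 to 20); the epoxy aldehyde branch (steps 1 to 3) joins at step 18.

Steps most likely to fail, riskiest first:

**Step 18.** What may go wrong: poor facial selectivity of the alkenylzinc addition at C5 if ligand and β-epoxide are mismatched, incomplete regiocontrol in the hydrozirconation, or loss of the β,γ-epoxy aldehyde by elimination before the carbon–carbon bond forms. The fallback sets out from 26 and 5 and sets C5 by reagent-controlled ketone reduction instead of carbonyl addition. Hydrozirconation of 26 and iodinolysis would give the (E)-alkenyl iodide F1, which can be purified from its regioisomer. A Nozaki–Hiyama–Kishi coupling of F1 with 5 (CrCl2, NiCl2 cat., DMSO) would give the epoxy alcohols F2 as both C5 epimers. Oxidation with Dess–Martin periodinane and NaHCO3 would give the epoxy enone F3. Corey–Bakshi–Shibata reduction with the (S)-oxazaborolidine and catecholborane should then give the (R)-carbinol, which is compound 29; treated with CSA as in the main route it comes back at compound 30.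

**Step 15.** What may go wrong: insufficient discrimination between the two C–Br bonds, giving a mixture of alkene isomers, or double methylation. The fallback sets out from ketone 21 and relies on thermodynamic control. Addition of CH2=C(CH3)MgBr with CeCl3 would give the tertiary allylic alcohol F4. Babler–Dauben oxidative transposition with [C5H5NH][CrO3Cl] would give the tetrasubstituted enal F5 as a mixture of alkene isomers. Iodine-catalysed equilibration and chromatography should secure the Z isomer, in which the formyl group (smaller in-plane demand than methyl) lies syn to the substituted ring carbon. Reduction with NaBH4 and CeCl3 then comes back at compound 25.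

**Step 8.** What may go wrong: methyl delivery from the wrong face of the ketone, or enolisation instead of addition. The fallback sets out from ketone 14 and reverses the order in which carbon and oxygen are attached. Wittig methylenation (Ph3P=CH2, toluene, 80 °C) would give the methylidene compound F6. Epoxidation with mCPBA should occur at the more electron-rich 1,1-disubstituted alkene, from the same face that a carbon nucleophile prefers, so the oxygen ends where the methyl would otherwise have gone, giving the spiro-epoxide F7. Opening at the CH2 terminus with LiBHEt3 comes back at compound 15.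

Further compounds
F1 | step 18 | (E)-alkenyl iodide from 26, iodine on the methyl-bearing alkene carbon | I/C(C)=C/CC[C@@]1(C)[C@H](CCCO[Si](C)(C)C(C)(C)C)/C(=C(/C)CO[Si](C)(C)C(C)(C)C)CC[C@]1(C)O[Si](CC)(CC)CC
F2 | step 18 | epoxy alcohols, both C2 epimers of 29 | CC(C)=CCC[C@@]1(C)O[C@@H]1CC(O)/C(C)=C/CC[C@@]2(C)[C@H](CCCO[Si](C)(C)C(C)(C)C)/C(=C(/C)CO[Si](C)(C)C(C)(C)C)CC[C@]2(C)O[Si](CC)(CC)CC
F3 | step 18 | (3E)-epoxy enone, the 2-ketone corresponding to 29 | CC(C)=CCC[C@@]1(C)O[C@@H]1CC(=O)/C(C)=C/CC[C@@]2(C)[C@H](CCCO[Si](C)(C)C(C)(C)C)/C(=C(/C)CO[Si](C)(C)C(C)(C)C)CC[C@]2(C)O[Si](CC)(CC)CC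
F4 | step 15 | (2S,3S,4S)-2-{3-[(tert-butyldimethylsilyl)oxy]propyl}-3,4-dimethyl-3-(pent-3-yn-1-yl)-1-(prop-1-en-2-yl)-4-[(triethylsilyl)oxy]cyclohexan-1-ol, C1 epimers | CC#CCC[C@@]1(C)[C@H](CCCO[Si](C)(C)C(C)(C)C)C(O)(C(C)=C)CC[C@]1(C)O[Si](CC)(CC)CC
F5 | step 15 | (2Z)-2-[(2R,3S,4S)-2-{3-[(tert-butyldimethylsilyl)oxy]propyl}-3,4-dimethyl-3-(pent-3-yn-1-yl)-4-[(triethylsilyl)oxy]cyclohexylidene]propanal | CC#CCC[C@@]1(C)[C@H](CCCO[Si](C)(C)C(C)(C)C)/C(=C(/C)C=O)CC[C@]1(C)O[Si](CC)(CC)CC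
F6 | step 8 | tert-butyl{3-[(1S,2S)-6,6-dimethoxy-2-methyl-3-methylidene-2-(prop-2-en-1-yl)cyclohexyl]propoxy}dimethylsilane | C=CC[C@@]1(C)[C@H](CCCO[Si](C)(C)C(C)(C)C)C(OC)(OC)CCC1=C
F7 | step 8 | (3S,4S,5S)-5-{3-[(tert-butyldimethylsilyl)oxy]propyl}-6,6-dimethoxy-4-methyl-4-(prop-2-en-1-yl)-1-oxaspiro[2.5]octane | C=CC[C@@]1(C)[C@H](CCCO[Si](C)(C)C(C)(C)C)C(OC)(OC)CC[C@@]12CO2
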